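**Retrosynthetic overview**
1. Feature: in ring A of the upper chroman, the ring oxygen O1 sits on C8a and the diarylmethine carbon C4 sits on the neighbouring C4a. These two adjacent ring A carbons are read as an aryne, and the chain O1–C2–C3–C4 as a 2,3-diaryloxetane that opens at its benzylic C–O bond.
2. Key disconnection: O1–C8a and C4–C4a, by insertion of 5-benzyloxy-3-chlorobenzyne into the trans-oxetane that has ring B on C3 and ring D on C2. The chlorine at C5 steers the addition and leaves with the four benzyl groups in the last step.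
3. Oxetane: an anti-aldol joins a ring B arylacetyl oxazolidinone to the ring D aldehyde (C3–C4 bond, sets upper C3). Reduction, primary tosylation and 4-exo-tet closure follow.
4. Ring D aldehyde: the same imide, brominated, is benzylated under auxiliary control (sets lower C3), reduced and closed to the lower chroman by Mitsunobu etherification. Br is then exchanged for CHO.
5. Order of ring formation: lower pyran ring, oxetane, upper pyran ring (by expansion of the oxetane). All benzene rings are bought.

Key step: step 22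

Labels: the upper chroman consists of ring A (benzo) and its pyran ring; ring B sits on C3 and ring D on C4. The lower isoflavan is the chroman on C5 of ring D.
Assumption: the MgCl2-catalysed anti-aldol of an N-acyloxazolidinone is taken to proceed through the magnesium-chelated (Z)-enolate on the face away from the auxiliary benzyl group, the same facial sense as enolate alkylation, so that one (S)-configured imide sets both C3 centres.

**Route**

Step 1
Reactants: 1 2-hydroxy-4-methoxybenzaldehyde
Product: 2 2-(benzyloxy)-4-methoxybenzaldehyde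
Conditions: BnBr, K2CO3, DMF, 60 °C
Reagents that add atoms: benzyl bromide, BrCc1ccccc1
Why: Williamson ether synthesis on the phenoxide should be clean, and benzyl is chosen so that every phenol mask of the route falls in the final hydrogenolysis.

Step 2
Reactants: 2 2-(benzyloxy)-4-methoxybenzaldehyde
Product: 4 2-[2-(benzyloxy)-4-methoxyphenyl]acetonitrile, via N-(1-tosylvinyl)formamide 3 (not isolated)
Conditions: TosMIC, KOt-Bu, DME, −40 °C; then MeOH, reflux
Reagents that add atoms: tosylmethyl isocyanide (TosMIC), Cc1ccc(S(=O)(=O)C[N+]#[C-])cc1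
Why: Van Leusen reductive cyanation, in which the TosMIC anion adds to the aldehyde, the oxazoline opens to 3, and methanolysis of the formyl group followed by loss of sulfinate gives the nitrile that is one carbon longer.

Step 3
Reactants: 4 2-[2-(benzyloxy)-4-methoxyphenyl]acetonitrile
Product: 5 2-[2-(benzyloxy)-4-methoxyphenyl]acetic acid
Conditions: KOH, EtOH–H2O, reflux; then aq. HCl
Reagents that add atoms: potassium hydroxide, [K+].[OH-]; water, O
Why: Alkaline nitrile hydrolysis, to which aryl benzyl and aryl methyl ethers are inert.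

Step 4
Reactants: 5 2-[2-(benzyloxy)-4-methoxyphenyl]acetic acid; 6 (S)-4-benzyloxazolidin-2-one
Product: 8 (S)-4-benzyl-3-{2-[2-(benzyloxy)-4-methoxyphenyl]acetyl}oxazolidin-2-one, via mixed pivalic anhydride 7 (not isolated)
Conditions: PivCl, Et3N, THF, −20 °C; then LiCl, 6, −20 °C → rt
Reagents that add atoms: none
Why: N-acylation of the oxazolidinone through a mixed anhydride with LiCl/Et3N activation, which attacks the less hindered arylacetyl carbonyl and avoids strong base and ketene formation.

Step 5
Reactants: 9 4-(benzyloxy)-2-hydroxybenzaldehyde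
Product: 10 4-(benzyloxy)-2-(methoxymethoxy)benzaldehyde
Conditions: MOMCl, i-Pr2NEt, CH2Cl2, 0 °C → reflux
Reagents that add atoms: chloromethyl methyl ether, COCCl
Why: Acetal-type O-alkylation of the phenol gives a mask that is orthogonal to benzyl and survives hydride, enolate and neutral bromination conditions.

Step 6
Reactants: 10 4-(benzyloxy)-2-(methoxymethoxy)benzaldehyde
Product: 11 [4-(benzyloxy)-2-(methoxymethoxy)phenyl]methanol
Conditions: NaBH4, MeOH–THF, 0 °C
Reagents that add atoms: none
Why: Borohydride reduction of an aromatic aldehyde, with no other reducible group present.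

Step 7
Reactants: 11 [4-(benzyloxy)-2-(methoxymethoxy)phenyl]methanol
Product: 12 4-(benzyloxy)-1-(bromomethyl)-2-(methoxymethoxy)benzene
Conditions: CBr4, PPh3, CH2Cl2, 0 °C; short filtration, used at once
Reagents that add atoms: carbon tetrabromide, BrC(Br)(Br)Br
Why: The Appel reaction makes the bromide under neutral conditions, which spares the MOM acetal and limits self-alkylation of this electron-rich benzylic halide.

Step 8
Reactants: 8 (S)-4-benzyl-3-{2-[2-(benzyloxy)-4-methoxyphenyl]acetyl}oxazolidin-2-one
Product: 13 (S)-4-benzyl-3-{2-[2-(benzyloxy)-5-bromo-4-methoxyphenyl]acetyl}oxazolidin-2-one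
Conditions: NBS, MeCN, 0 °C, dark
Reagents that add atoms: N-bromosuccinimide, O=C1CCC(=O)N1Br
Why: Electrophilic aromatic bromination goes to C5 of the resorcinol diether ring (para to OBn, ortho to OMe), because C3 is flanked by two alkoxy groups and the other phenyl rings are not activated.

Step 9
Reactants: 13 (S)-4-benzyl-3-{2-[2-(benzyloxy)-5-bromo-4-methoxyphenyl]acetyl}oxazolidin-2-one; 12 4-(benzyloxy)-1-(bromomethyl)-2-(methoxymethoxy)benzene
Product: 15 (S)-4-benzyl-3-{(2S)-2-[2-(benzyloxy)-5-bromo-4-methoxyphenyl]-3-[4-(benzyloxy)-2-(methoxymethoxy)phenyl]propanoyl}oxazolidin-2-one, via sodium (Z)-enolate 14 (not isolated)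
Conditions: NaN(SiMe3)2, THF, −78 °C; then 12, −78 → −30 °C
Reagents that add atoms: none
Why: Evans asymmetric alkylation, in which the sodium-chelated (Z)-enolate 14 is benzylated on the face away from the auxiliary benzyl group and so sets the future lower C3 as S.

Step 10
Reactants: 15 the alkylated imide
Product: 16 (2S)-2-[2-(benzyloxy)-5-bromo-4-methoxyphenyl]-3-[4-(benzyloxy)-2-(methoxymethoxy)phenyl]propan-1-ol
Conditions: LiBH4, THF–Et2O, 0 °C
Reagents that add atoms: none
Why: Reductive removal of the oxazolidinone auxiliary with LiBH4 does not enolise the substrate, so the α-aryl stereocentre is kept, and the aryl bromide and acetal are untouched.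

Step 11
Reactants: 16 the MOM-protected alcohol
Product: 17 5-(benzyloxy)-2-{(2S)-2-[2-(benzyloxy)-5-bromo-4-methoxyphenyl]-3-hydroxypropyl}phenol
Conditions: HCl (cat.), MeOH–THF, 45 °C
Reagents that add atoms: none
Why: Acid-catalysed transacetalisation to methanol frees the phenol, while the benzyl ethers and the stereocentre are inert.

Step 12
Reactants: 17 the phenol alcohol
Product: 18 (3S)-7-(benzyloxy)-3-[2-(benzyloxy)-5-bromo-4-methoxyphenyl]chroman
Conditions: PPh3, DIAD, THF, 0 °C → rt
Reagents that add atoms: none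
Why: Intramolecular Mitsunobu etherification closes the lower pyran ring 6-exo-tet at the primary carbon, so C3 is not touched.

Step 13
Reactants: 18 the bromo-isoflavan
Product: 20 4-(benzyloxy)-5-[(3S)-7-(benzyloxy)chroman-3-yl]-2-methoxybenzaldehyde, via aryllithium 19 (not isolated)
Conditions: n-BuLi, THF, −78 °C; then DMF, −78 → 0 °C; H2O
Reagents that add atoms: N,N-dimethylformamide, CN(C)C=O
Why: Bromine–lithium exchange followed by formylation places CHO exactly where bromine stood, which avoids the competition between ring D and the equally activated lower benzo ring that a direct formylation would face.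

Step 14
Reactants: 8 (S)-4-benzyl-3-{2-[2-(benzyloxy)-4-methoxyphenyl]acetyl}oxazolidin-2-one; 20 4-(benzyloxy)-5-[(3S)-7-(benzyloxy)chroman-3-yl]-2-methoxybenzaldehyde
Product: 21 (S)-4-benzyl-3-[(2R,3S)-2-[2-(benzyloxy)-4-methoxyphenyl]-3-{4-(benzyloxy)-5-[(3S)-7-(benzyloxy)chroman-3-yl]-2-methoxyphenyl}-3-(trimethylsilyloxy)propanoyl]oxazolidin-2-one
Conditions: MgCl2 (20 mol %), Et3N, TMSCl, EtOAc, rt
Reagents that add atoms: chlorotrimethylsilane, C[Si](C)(C)Cl
Why: Magnesium halide-catalysed direct anti-aldol of an N-acyloxazolidinone with a non-enolisable electron-rich aromatic aldehyde, in which soft enolisation gives the chelated (Z)-enolate, the auxiliary sets the α-carbon (future upper C3), the anti carbinol is formed and silylation makes the addition irreversible.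

Step 15
Reactants: 21 the silylated anti-aldol
Product: 23 (1S,2S)-2-[2-(benzyloxy)-4-methoxyphenyl]-1-{4-(benzyloxy)-5-[(3S)-7-(benzyloxy)chroman-3-yl]-2-methoxyphenyl}propane-1,3-diol, via silyl ether alcohol 22 (not isolated)
Conditions: LiBH4, THF–Et2O, 0 °C; crude 22, then K2CO3 (cat.), MeOH, 0 °C
Reagents that add atoms: none
Why: Reductive auxiliary removal is run on the silyl ether so that no β-alkoxide can trigger a retro-aldol, and the basic methanolysis of the TMS ether that follows avoids all acid on the very ionisable ring D carbinol.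

Step 16
Reactants: 23 the anti-diol
Product: 24 (2S,3S)-2-[2-(benzyloxy)-4-methoxyphenyl]-3-{4-(benzyloxy)-5-[(3S)-7-(benzyloxy)chroman-3-yl]-2-methoxyphenyl}-3-hydroxypropyl 4-methylbenzenesulfonate
Conditions: TsCl, Et3N, DMAP (cat.), CH2Cl2, 0 °C
Reagents that add atoms: 4-toluenesulfonyl chloride, Cc1ccc(S(=O)(=O)Cl)cc1
Why: Selective sulfonylation, since the primary hydroxyl reacts much faster than the secondary carbinol that is flanked by two aryl-bearing carbons.

Step 17
Reactants: 24 the primary tosylate
Product: 25 (2S,3S)-3-[2-(benzyloxy)-4-methoxyphenyl]-2-{4-(benzyloxy)-5-[(3S)-7-(benzyloxy)chroman-3-yl]-2-methoxyphenyl}oxetane (2,3-trans)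
Conditions: NaH, THF, 0 → 40 °C; chromatography on Et3N-deactivated silica
Reagents that add atoms: none
Why: Intramolecular Williamson etherification (4-exo-tet) displaces the primary tosylate, so neither stereocentre is touched and the anti-diol maps onto the trans-oxetane.

Step 18
Reactants: 26 4-(benzyloxy)phenol
Product: 27 4-(benzyloxy)-2-chlorophenol
Conditions: SO2Cl2, CH2Cl2–Et2O, 0 °C, dark
Reagents that add atoms: sulfuryl chloride, O=S(=O)(Cl)Cl
Why: Electrophilic chlorination of a para-blocked phenol goes ortho to the free hydroxyl, which is the stronger director.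

Step 19
Reactants: 27 4-(benzyloxy)-2-chlorophenol
Product: 28 4-(benzyloxy)-2-bromo-6-chlorophenol
Conditions: NBS, i-Pr2NH (cat.), CH2Cl2, 0 °C
Reagents that add atoms: N-bromosuccinimide, O=C1CCC(=O)N1Br
Why: Amine-catalysed ortho-bromination of a phenol fills the one remaining position next to the hydroxyl.

Step 20
Reactants: 28 4-(benzyloxy)-2-bromo-6-chlorophenol
Product: 29 [4-(benzyloxy)-2-bromo-6-chlorophenoxy]trimethylsilane
Conditions: HN(SiMe3)2, THF, reflux; evaporate
Reagents that add atoms: hexamethyldisilazane, C[Si](C)(C)N[Si](C)(C)C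
Why: O-silylation with a disilazane gives only a volatile co-product, so the moisture-sensitive silyl ether can be used after evaporation.

Step 21
Reactants: 29 [4-(benzyloxy)-2-bromo-6-chlorophenoxy]trimethylsilane
Product: 32 4-(benzyloxy)-2-chloro-6-(trimethylsilyl)phenyl trifluoromethanesulfonate, via aryllithium 30 (not isolated), via lithium phenoxide 31 (not isolated)
Conditions: n-BuLi, THF, −78 °C; then Tf2O, −78 → 0 °C
Reagents that add atoms: trifluoromethanesulfonic anhydride, O=S(=O)(OS(=O)(=O)C(F)(F)F)C(F)(F)F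
Why: Bromine–lithium exchange followed by retro-Brook O→C silyl migration and triflation of the phenoxide is the standard entry to ortho-silylaryl triflates, and the chlorine is meta to the lithiated carbon and so cannot be eliminated.

Step 22
Reactants: 25 the trans-2,3-diaryloxetane; 32 4-(benzyloxy)-2-chloro-6-(trimethylsilyl)phenyl trifluoromethanesulfonate
Product: 35 (3S,4S)-7-(benzyloxy)-3-[2-(benzyloxy)-4-methoxyphenyl]-4-{4-(benzyloxy)-5-[(3S)-7-(benzyloxy)chroman-3-yl]-2-methoxyphenyl}-5-chlorochroman (3,4-trans), via aryne 33 (not isolated), via oxonium zwitterion 34 (not isolated)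
Conditions: CsF, 4 Å MS, PhMe–MeCN (4:1), 40 °C, 32 (2 equiv) added by syringe pump
Reagents that add atoms: none
Why: Proposed new method: fluoride desilylates 32 and triflate departs to give aryne 33, the strained and Lewis-basic oxetane oxygen of 25 adds to the aryne carbon remote from chlorine (future C8a) to give zwitterion 34, the benzylic C–O bond of the oxonium ion breaks with release of ring strain, and the aryl anion at future C4a captures the benzylic carbon, so that O1–C8a and C4–C4a form and the C–O σ-bond ends up inserted across the aryne. The closest known reaction types are the insertion of arynes into the benzylic C–O bond of styrene oxides to give 2,3-dihydrobenzofurans and the aryne-triggered opening of cyclic ethers through O-aryl oxonium ions, but ring expansion of an oxetane to a chroman has not been shown. The one ring that closes, the upper pyran ring, does so by a six-membered collapse of aryl anion on cation, formally 6-exo-trig on the exocyclic C=C bond of the quinone-methide form of ring D. C4 is the only new stereocentre and is controlled by C3, because front-side collapse within the tight zwitterion (retention at the former oxetane C2) and attack on a free planar cation anti to ring B both lead to the 3,4-trans product from the trans-oxetane. Regioselectivity of O-attack is secured by the chlorine next to the triple bond, which distorts the aryne and stabilises the anion at C4a inductively and so overrides the weak opposite bias of the benzyloxy group, and site selectivity of C–O cleavage is secured by the ortho-methoxy and para-benzyloxy donors of ring D, which leave the primary CH2–O bond untouched. The collapse must outrun proton transfer to the aryl anion and loss of chloride from it, which is why a mostly non-polar aprotic medium, molecular sieves and slow release of the aryne are specified.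

Step 23
Reactants: 35 the 5-chloro tetra-O-benzyl ether
Product: 36 CNP0152030.1, (3S,4R)-4-{4-hydroxy-5-[(3S)-7-hydroxychroman-3-yl]-2-methoxyphenyl}-3-(2-hydroxy-4-methoxyphenyl)chroman-7-ol
Conditions: H2 (3 atm), 10% Pd/C, NaOAc, THF–MeOH, rt
Reagents that add atoms: none
Why: Palladium-catalysed hydrogenolysis cleaves the four aryl benzyl ethers and, with acetate taking up the acid, the aryl C–Cl bond in one operation without touching any stereocentre, and the C4 descriptor changes from S to R only because loss of chlorine lowers the rank of C4a.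

**Compound list**
1 | 2-hydroxy-4-methoxybenzaldehyde | COc1ccc(C=O)c(O)c1 | starting material
2 | 2-(benzyloxy)-4-methoxybenzaldehyde | COc1ccc(C=O)c(OCc2ccccc2)c1 | intermediate
3 | N-{2-[2-(benzyloxy)-4-methoxyphenyl]-1-tosylethenyl}formamide (present as its potassium salt, alkene geometry not defined) | COc1ccc(C=C(NC=O)S(=O)(=O)c2ccc(C)cc2)c(OCc2ccccc2)c1 | intermediate
4 | 2-[2-(benzyloxy)-4-methoxyphenyl]acetonitrile | COc1ccc(CC#N)c(OCc2ccccc2)c1 | intermediate
5 | 2-[2-(benzyloxy)-4-methoxyphenyl]acetic acid | COc1ccc(CC(=O)O)c(OCc2ccccc2)c1 | intermediate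
6 | (S)-4-benzyloxazolidin-2-one | O=C1N[C@@H](Cc2ccccc2)CO1 | starting material
7 | 2-[2-(benzyloxy)-4-methoxyphenyl]acetic pivalic anhydride | COc1ccc(CC(=O)OC(=O)C(C)(C)C)c(OCc2ccccc2)c1 | intermediate
8 | (S)-4-benzyl-3-{2-[2-(benzyloxy)-4-methoxyphenyl]acetyl}oxazolidin-2-one | COc1ccc(CC(=O)N2[C@@H](Cc3ccccc3)COC2=O)c(OCc2ccccc2)c1 | intermediate
9 | 4-(benzyloxy)-2-hydroxybenzaldehyde | O=Cc1ccc(OCc2ccccc2)cc1O | starting material
10 | 4-(benzyloxy)-2-(methoxymethoxy)benzaldehyde | COCOc1cc(OCc2ccccc2)ccc1C=O | intermediate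
11 | [4-(benzyloxy)-2-(methoxymethoxy)phenyl]methanol | COCOc1cc(OCc2ccccc2)ccc1CO | intermediate
12 | 4-(benzyloxy)-1-(bromomethyl)-2-(methoxymethoxy)benzene | COCOc1cc(OCc2ccccc2)ccc1CBr | intermediate
13 | (S)-4-benzyl-3-{2-[2-(benzyloxy)-5-bromo-4-methoxyphenyl]acetyl}oxazolidin-2-one | COc1cc(OCc2ccccc2)c(CC(=O)N2[C@@H](Cc3ccccc3)COC2=O)cc1Br | intermediate
14 | sodium (Z)-enolate of 13 | COc1cc(OCc2ccccc2)c(/C=C(\[O-])N2[C@@H](Cc3ccccc3)COC2=O)cc1Br.[Na+] | intermediate
15 | (S)-4-benzyl-3-{(2S)-2-[2-(benzyloxy)-5-bromo-4-methoxyphenyl]-3-[4-(benzyloxy)-2-(methoxymethoxy)phenyl]propanoyl}oxazolidin-2-one | COc1cc(OCc2ccccc2)c([C@H](Cc2ccc(OCc3ccccc3)cc2OCOC)C(=O)N2[C@@H](Cc3ccccc3)COC2=O)cc1Br | intermediate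
16 | (2S)-2-[2-(benzyloxy)-5-bromo-4-methoxyphenyl]-3-[4-(benzyloxy)-2-(methoxymethoxy)phenyl]propan-1-ol | COc1cc(OCc2ccccc2)c([C@H](Cc2ccc(OCc3ccccc3)cc2OCOC)CO)cc1Br | intermediate
17 | 5-(benzyloxy)-2-{(2S)-2-[2-(benzyloxy)-5-bromo-4-methoxyphenyl]-3-hydroxypropyl}phenol | COc1cc(OCc2ccccc2)c([C@H](Cc2ccc(OCc3ccccc3)cc2O)CO)cc1Br | intermediate
18 | (3S)-7-(benzyloxy)-3-[2-(benzyloxy)-5-bromo-4-methoxyphenyl]chroman | COc1cc(OCc2ccccc2)c([C@H]2COc3cc(OCc4ccccc4)ccc3C2)cc1Br | intermediate
19 | aryllithium from 18 (Li in place of Br) | COc1cc(OCc2ccccc2)c([C@H]2COc3cc(OCc4ccccc4)ccc3C2)cc1[Li] | intermediate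
20 | 4-(benzyloxy)-5-[(3S)-7-(benzyloxy)chroman-3-yl]-2-methoxybenzaldehyde | COc1cc(OCc2ccccc2)c([C@H]2COc3cc(OCc4ccccc4)ccc3C2)cc1C=O | intermediate
21 | (2R,3S)-anti-aldol TMS ether on the (S)-auxiliary (ring B on C2, ring D and OTMS on C3) | COc1ccc([C@H]([C@H](O[Si](C)(C)C)c2cc([C@H]3COc4cc(OCc5ccccc5)ccc4C3)c(OCc3ccccc3)cc2OC)C(=O)N2[C@@H](Cc3ccccc3)COC2=O)c(OCc2ccccc2)c1 | intermediate
22 | (2S,3S)-2-(ring B)-3-(ring D)-3-(trimethylsilyloxy)propan-1-ol | COc1ccc([C@H]([C@H](O[Si](C)(C)C)c2cc([C@H]3COc4cc(OCc5ccccc5)ccc4C3)c(OCc3ccccc3)cc2OC)CO)c(OCc2ccccc2)c1 | intermediate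
23 | (1S,2S)-2-(ring B)-1-(ring D)propane-1,3-diol (anti) | COc1ccc([C@H]([C@H](O)c2cc([C@H]3COc4cc(OCc5ccccc5)ccc4C3)c(OCc3ccccc3)cc2OC)CO)c(OCc2ccccc2)c1 | intermediate
24 | primary 4-methylbenzenesulfonate of 23, (2S,3S) | COc1ccc([C@H]([C@H](O)c2cc([C@H]3COc4cc(OCc5ccccc5)ccc4C3)c(OCc3ccccc3)cc2OC)COS(=O)(=O)c2ccc(C)cc2)c(OCc2ccccc2)c1 | intermediate
25 | (2S,3S)-trans-2,3-diaryloxetane (ring B on C3, ring D with the lower (3S)-isoflavan on C2) | COc1ccc([C@H]2CO[C@@H]2c2cc([C@H]3COc4cc(OCc5ccccc5)ccc4C3)c(OCc6ccccc6)cc2OC)c(OCc7ccccc7)c1 | intermediate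
26 | 4-(benzyloxy)phenol | Oc1ccc(OCc2ccccc2)cc1 | starting material
27 | 4-(benzyloxy)-2-chlorophenol | Oc1ccc(OCc2ccccc2)cc1Cl | intermediate
28 | 4-(benzyloxy)-2-bromo-6-chlorophenol | Oc1c(Cl)cc(OCc2ccccc2)cc1Br | intermediate
29 | [4-(benzyloxy)-2-bromo-6-chlorophenoxy]trimethylsilane | C[Si](C)(C)Oc1c(Cl)cc(OCc2ccccc2)cc1Br | intermediate
30 | aryllithium from 29 (Li in place of Br) | C[Si](C)(C)Oc1c(Cl)cc(OCc2ccccc2)cc1[Li] | intermediate
31 | lithium 4-(benzyloxy)-2-chloro-6-(trimethylsilyl)phenoxide | C[Si](C)(C)c1cc(OCc2ccccc2)cc(Cl)c1[O-].[Li+] | intermediate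
32 | 4-(benzyloxy)-2-chloro-6-(trimethylsilyl)phenyl trifluoromethanesulfonate | C[Si](C)(C)c1cc(OCc2ccccc2)cc(Cl)c1OS(=O)(=O)C(F)(F)F | intermediate
33 | 5-(benzyloxy)-3-chlorobenzyne | ClC1=CC(OCc2ccccc2)=CC#C1 | intermediate
34 | O-aryl oxetanium / aryl anion zwitterion | COc1ccc([C@H]2C[O+](c3cc(OCc4ccccc4)cc(Cl)[c-]3)[C@@H]2c2cc([C@H]3COc4cc(OCc5ccccc5)ccc4C3)c(OCc3ccccc3)cc2OC)c(OCc2ccccc2)c1 | intermediate
35 | 5-chloro tetra-O-benzyl target, (3S,4S)-trans, lower (3S) | COc1ccc([C@H]2COc3cc(OCc4ccccc4)cc(Cl)c3[C@@H]2c2cc([C@H]3COc4cc(OCc5ccccc5)ccc4C3)c(OCc3ccccc3)cc2OC)c(OCc2ccccc2)c1 | intermediate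
36 | CNP0152030.1, (3S,4R)-trans, lower (3S) | COc1ccc([C@H]2COc3cc(O)ccc3[C@@H]2c2cc([C@H]3COc4cc(O)ccc4C3)c(O)cc2OC)c(O)c1 | target

**Step count and risks**
Total steps: 23. Longest linear sequence: 16 steps (1–4, 8–17, 22, 23).

Steps most likely to fail:

1. Step 22. The aryl anion of the zwitterion may take a proton from C3–H (ring-opening elimination) or from the medium. It may also expel the neighbouring chloride, and fluoride may open the oxonium ion before the C–C bond forms. The fallback uses known chemistry, sets out from diol 23 and comes back at 36.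
   - The primary hydroxyl of 23 is etherified with commercial 3-(benzyloxy)phenol under Mitsunobu conditions (PPh3, DIAD, THF, 0 °C) to give the aryl ether carbinol F1.
   - A catalytic Lewis acid (BF3·OEt2 or Bi(OTf)3, CH2Cl2, −40 °C) then ionises the ring D carbinol. The cation alkylates the aryloxy ring para to its benzyloxy group in an intramolecular Friedel–Crafts cycloalkylation that closes anti to ring B, giving the chlorine-free tetra-O-benzyl ether F2.
   - Hydrogenolysis of F2 under the conditions of step 23, without acetate, should give 36.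

2. Step 17. The γ-tosyloxy alkoxide may undergo Grob-type fragmentation into an aromatic aldehyde and a styrene instead of the 4-exo-tet closure, and the strained, acid-labile ether may be lost on isolation. The fallback sets out from diol 23 and comes back at 25. The sulfonate/alkoxide pair is abandoned for a Mitsunobu-type cyclodehydration of the 1,3-diol (PPh3, DIAD, toluene, 0 °C → rt). The primary hydroxyl is activated as an alkoxyphosphonium ion and the carbinol closes without ever being a free metal alkoxide. This fallback makes no new compound (F0).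

3. Step 14. Possible failures are sluggish addition to the hindered ortho-substituted aldehyde, erosion of anti or facial selectivity with the arylacetyl imide, and reversal of the aldol before silylation. The fallback sets out from acid 5 and aldehyde 20 and comes back at 35.
   - Acid 5 is coupled as in step 4 with (R)-4-benzyloxazolidin-2-one to give the enantiomeric-auxiliary imide F3.
   - A boron-mediated Evans syn-aldol (Bu2BOTf, i-Pr2NEt, CH2Cl2, −78 → 0 °C) with 20 gives the syn-aldol F4, which has the same configuration at the α-carbon.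
   - LiBH4 gives the syn-diol F5, selective tosylation gives the primary tosylate F6, and NaH closes the cis-oxetane F7.
   - F7 enters step 22 in place of 25 and should converge on 35, provided the benzylic carbon ionises fully so that C3 alone decides the new C4 centre.

Further compounds
F1 | step 22 | (1S,2S)-3-[3-(benzyloxy)phenoxy]-2-[2-(benzyloxy)-4-methoxyphenyl]-1-{4-(benzyloxy)-5-[(3S)-7-(benzyloxy)chroman-3-yl]-2-methoxyphenyl}propan-1-ol | COc1ccc([C@H]([C@H](O)c2cc([C@H]3COc4cc(OCc5ccccc5)ccc4C3)c(OCc3ccccc3)cc2OC)COc2cccc(OCc3ccccc3)c2)c(OCc2ccccc2)c1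
F2 | step 22 | tetra-O-benzyl ether of the target, (3S,4R)-trans, lower (3S) | COc1ccc([C@H]2COc3cc(OCc4ccccc4)ccc3[C@@H]2c2cc([C@H]3COc4cc(OCc5ccccc5)ccc4C3)c(OCc3ccccc3)cc2OC)c(OCc2ccccc2)c1
F0 | step 17 | none | none
F3 | step 14 | (R)-4-benzyl-3-{2-[2-(benzyloxy)-4-methoxyphenyl]acetyl}oxazolidin-2-one | COc1ccc(CC(=O)N2[C@H](Cc3ccccc3)COC2=O)c(OCc2ccccc2)c1
F4 | step 14 | (2R,3R)-syn-aldol on the (R)-auxiliary | COc1ccc([C@H]([C@@H](O)c2cc([C@H]3COc4cc(OCc5ccccc5)ccc4C3)c(OCc3ccccc3)cc2OC)C(=O)N2[C@H](Cc3ccccc3)COC2=O)c(OCc2ccccc2)c1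
F5 | step 14 | (1R,2S)-syn-diol | COc1ccc([C@H]([C@@H](O)c2cc([C@H]3COc4cc(OCc5ccccc5)ccc4C3)c(OCc3ccccc3)cc2OC)CO)c(OCc2ccccc2)c1
F6 | step 14 | primary 4-methylbenzenesulfonate of F5 | COc1ccc([C@H]([C@@H](O)c2cc([C@H]3COc4cc(OCc5ccccc5)ccc4C3)c(OCc3ccccc3)cc2OC)COS(=O)(=O)c2ccc(C)cc2)c(OCc2ccccc2)c1
F7 | step 14 | (2R,3S)-cis-2,3-diaryloxetane | COc1ccc([C@H]2CO[C@H]2c2cc([C@H]3COc4cc(OCc5ccccc5)ccc4C3)c(OCc3ccccc3)cc2OC)c(OCc2ccccc2)c1
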